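A small charge of J closes in part to the ring E, and a larger one may also drop crystals Q, so for each flask I set two amounts side by side: the E its charge can make in the time allowed, and the ceiling on free E, its solubility.

| flask | J | remark | time |
|---|---|---|---|
| south-east | 0.037 M | run made earlier |  |
| south-west | 0.074 M | run made earlier |  |
| dusk | 0.012 M |  | 2.5 h |
| summer | 0.025 M |  | 2.5 h |
| midnight | 0.050 M |  | 2.5 h |
| spring | 0.10 M |  | 2.5 h |

| run | time / min | E / % | J / % |
|---|---|---|---|
| south-east | 10.0 | 10.6 | 80.0 |
| south-east | 25.0 | 21.5 | 60.3 |
| south-east | 50.0 | 33.8 | 41.4 |
| south-east | 80.0 | 40.5 | 29.7 |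
| south-west | 20.0 | 16.7 | 56.1 |
| south-west | 40.0 | 25.4 | 36.8 |
| south-west | 60.0 | 31.3 | 26.8 |
| south-west | 80.0 | 35.1 | 20.5 |

(readings scatter by 0.3 percentage points)

- [E] (only what is free in solution) at the end for dusk, summer, midnight, spring, in this order
- how the row runs (hardly changes / rises, then falls / falls, then rises / falls all the way / rises all the way)

- a species is counted by the J in it: one D counts as two
- amounts and yields of E count Q too
- given per volume of solution although it is solid: Q
- what was read earlier has a scatter of 0.3 percentage points, one standard deviation
- reactions considered so far: J <-> E; 2 J -> D; Q <-> E; J -> Z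
- a step back or a flat step of under half a percent of the largest counts as no turn
- the concentration of E that is asked is that of its free form alone
- "hardly changes" means that all values lie within two and a half points (for a concentration: within two and a half percent of the largest)
- a step back or a flat step of under half a percent of the largest counts as no turn

From the first south-east reading I took k, the E formed per minute for each J present, as 0.0118 min⁻¹. Over the last stretch of each run, I took k times the J present, less the E that appeared, and read that gap as the flow from free E back to J: 0.0723 mM min⁻¹ in south-east and 0.0655 mM min⁻¹ in south-west. The south-west flow as read, with the scatter of the readings in it, was no larger, although its counted E averaged 0.0246 M. I therefore took its free E to match south-east's and the excess to be Q, and I read the ceiling S as the mean E of that south-east stretch, 0.0137 M.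

South-east had reached 40.5% of its charge by 80.0 min and was still climbing, so I allowed half of each charge as E at 2.5 h. That gave 0.00600 M for dusk and 0.0125 M for summer, both under S. Midnight's 0.0250 M and spring's 0.0500 M lay over it, so I put both at S: a row that climbs and then levels.

The forecast gave 0.0067 M, 0.0129 M, 0.014 M and 0.014 M, rises all the way, on the ground that “crystals appear to cap free E at S ≈ 0.014 M”.

The flask gave 0.00683 M, 0.0126 M, 0.0151 M and 0.0151 M: rises all the way.

    J ⇌ E (K = 2.50, k = 0.0120 min⁻¹)
    2 J → D (k = 0.160 M⁻¹ min⁻¹)
    Q ⇌ E, rate k3*(cs3 - [E]) while solid is left; crystals form when [E] > cs3 (solubility = 15.0 mM, k = 0.370 min⁻¹)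
    J → Z (k = 1.20 × 10⁻⁵ min⁻¹)

At 2.5 h, Q stood at 0% in summer, 14.2% in midnight and 22.1% in spring. Taking S from midnight's counted E of 44.4% leaves 16.9% of its charge as crystals, against the 14.2% it held. The same subtraction on spring's 37.2% leaves 23.4%, against 22.1%.

The runs come from a simulation for substances that don't exist, and the scatter is random.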